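The aryl ether bond O1–C8a of the 1,4-benzodioxane (from the oxygen on the aryl-bearing carbon C2 to ring B) is the disconnection on which everything rests. Because O1 and O4 are ortho neighbours on ring B, a threo 1-aryl-2-aryloxypropane-1,3-diol with iodine beside the ether oxygen holds its benzylic hydroxyl within six-ring reach of that carbon. A CuI-catalysed intramolecular Ullmann etherification then closes the dioxane ring in one operation, at the iodide only. It spares a ring B bromide that a final Heck reaction turns into the propenal. An Evans syn glycolate aldol sets both stereocentres beforehand, so the threo (1S,2S) chain becomes the trans (2S,3S) ring.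

Key step: step 7

Remark on numbering: atoms are labelled O1, C2 (aryl-bearing), C3 (hydroxymethyl-bearing), O4, C4a, C5 (OMe), C6, C7 (side chain), C8, C8a; ring A is the syringyl ring, ring B the benzo ring.
Assumption: compound 3 is taken as a catalogue compound; otherwise it needs one N-acylation of (R)-4-benzyloxazolidin-2-one with chloroacetyl chloride.

Step 1
Reactants: 1 4-bromo-2-methoxyphenol
Product: 2 4-bromo-2-iodo-6-methoxyphenol
Conditions: I2, NaHCO3, THF/H2O, rt
Reagents that add atoms: iodine, II
Why: Electrophilic aromatic iodination of the phenoxide, which directs ortho/para; the para position carries bromine and the other ortho position carries OMe, so only the free ortho carbon should react.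

Step 2
Reactants: 2 4-bromo-2-iodo-6-methoxyphenol; 3 (R)-4-benzyl-3-(chloroacetyl)oxazolidin-2-one
Product: 4 (R)-4-benzyl-3-[(4-bromo-2-iodo-6-methoxyphenoxy)acetyl]oxazolidin-2-one
Conditions: K2CO3, NaI (cat.), DMF, rt
Reagents that add atoms: none
Why: Williamson ether synthesis on an α-halo imide, a strongly activated SN2 electrophile, with Finkelstein catalysis by iodide; the auxiliary stereocentre is not acidic and should stay intact.

Step 3
Reactants: 5 syringaldehyde
Product: 6 3,5-dimethoxy-4-(methoxymethoxy)benzaldehyde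
Conditions: MOMCl, iPr2NEt, CH2Cl2, 0 °C to rt
Reagents that add atoms: chloromethyl methyl ether, COCCl
Why: O-alkylation of the phenol to an acetal-type ether that tolerates boron enolates, hydride, base and copper and is removed by aqueous acid at the end.

Step 4
Reactants: 4 (R)-4-benzyl-3-[(4-bromo-2-iodo-6-methoxyphenoxy)acetyl]oxazolidin-2-one; 6 3,5-dimethoxy-4-(methoxymethoxy)benzaldehyde
Product: 9 (R)-4-benzyl-3-[(2R,3S)-2-(4-bromo-2-iodo-6-methoxyphenoxy)-3-[3,5-dimethoxy-4-(methoxymethoxy)phenyl]-3-hydroxypropanoyl]oxazolidin-2-one, via Z-boron enolate 7 (not isolated), via boron aldolate 8 (not isolated)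
Conditions: Bu2BOTf, iPr2NEt, CH2Cl2, −78 to 0 °C; then 6, −78 to 0 °C; then pH 7 buffer, MeOH, H2O2, 0 °C
Reagents that add atoms: none
Why: Evans syn glycolate aldol: the Z-boron enolate reacts through a closed Zimmerman–Traxler chair, and the aldehyde approaches the face opposite the benzyl group of the (R)-auxiliary, which should set both new stereocentres as the (2R,3S) syn adduct.

Step 5
Reactants: 9 the syn aldol adduct
Product: 10 (1S,2S)-2-(4-bromo-2-iodo-6-methoxyphenoxy)-1-[3,5-dimethoxy-4-(methoxymethoxy)phenyl]propane-1,3-diol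
Conditions: LiBH4, MeOH (2 equiv), THF, 0 °C
Reagents that add atoms: none
Why: Reductive removal of the auxiliary, in which borohydride attacks the lithium-chelated exocyclic imide carbonyl; the cold, weakly basic medium should avoid retro-aldol and epimerization, and both aryl halides survive.

Step 6
Reactants: 10 the threo 1,3-diol
Product: 11 (1S,2S)-2-(4-bromo-2-iodo-6-methoxyphenoxy)-1-[3,5-dimethoxy-4-(methoxymethoxy)phenyl]-3-(trityloxy)propan-1-ol
Conditions: TrCl, Et3N, DMAP (cat.), CH2Cl2, rt
Reagents that add atoms: trityl chloride, ClC(c1ccccc1)(c1ccccc1)c1ccccc1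
Why: Tritylation, sterically selective for the primary hydroxyl over the secondary benzylic one; an ether that cannot migrate under base masks the only other oxygen that could close a six-membered ring.

Step 7
Reactants: 11 the trityl ether with free benzylic hydroxyl
Product: 12 (2S,3S)-7-bromo-2-[3,5-dimethoxy-4-(methoxymethoxy)phenyl]-5-methoxy-3-[(trityloxy)methyl]-2,3-dihydro-1,4-benzodioxine
Conditions: CuI (10 mol%), 3,4,7,8-tetramethyl-1,10-phenanthroline (20 mol%), Cs2CO3, toluene, 110 °C
Reagents that add atoms: none
Why: Cs2CO3 and the phenanthroline-bound monovalent copper convert the benzylic hydroxyl into a copper alkoxide, which activates the neighbouring aryl carbon–iodine bond (oxidative addition to a trivalent aryl copper alkoxide) and then forms the O1–C8a bond by reductive elimination, returning CuI. The closest known reaction type is the Ullmann-type copper-catalysed arylation of aliphatic alcohols with aryl iodides, including closures of 2-(2-halophenoxy)ethanols to 2,3-dihydro-1,4-benzodioxines. The 1,4-dioxane ring closes in a 6-exo sense, the oxygen attacking the arene carbon while iodide leaves outside the new ring. No stereocentre is formed or touched: C2 and C3 come from step 4, and the threo (1S,2S) chain maps onto the trans (2S,3S) ring with both substituents equatorial. The step needs arylation by the benzylic oxygen alone and at the iodide alone; the primary hydroxyl is a trityl ether, the phenol a MOM ether, and the bromide is para to O4, out of intramolecular reach and far less reactive toward copper. Copper is preferred to palladium because a palladium alkoxide of this secondary benzylic alcohol could undergo β-hydride elimination and palladium would also insert into the carbon–bromine bond.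

Step 8
Reactants: 12 the 7-bromobenzodioxane; 13 acrolein diethyl acetal
Product: 16 Bilagrewin, via Heck diethyl acetal 14 (not isolated), via protected enal 15 (not isolated)
Conditions: Pd(OAc)2 (5 mol%), nBu4NOAc, K2CO3, KCl, DMF, 90 °C; then 3 M aq HCl, THF, rt to 40 °C
Reagents that add atoms: water, O
Why: Mizoroki–Heck reaction in which syn insertion places the aryl group on the terminal alkene carbon and β-hydride elimination toward the benzylic hydrogen should give the (E)-alkenyl acetal, after which aqueous acid hydrolyses the acetal to the enal and cleaves the trityl and MOM ethers; the trans ring is the thermodynamic isomer, so reversible benzylic ionisation should not erode C2.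

Compound list
1 | 4-bromo-2-methoxyphenol | COc1cc(Br)ccc1O | starting material
2 | 4-bromo-2-iodo-6-methoxyphenol | COc1cc(Br)cc(I)c1O | intermediate
3 | (R)-4-benzyl-3-(chloroacetyl)oxazolidin-2-one | O=C(CCl)N1[C@H](Cc2ccccc2)COC1=O | starting material
4 | (R)-4-benzyl-3-[(4-bromo-2-iodo-6-methoxyphenoxy)acetyl]oxazolidin-2-one | COc1cc(Br)cc(I)c1OCC(=O)N1[C@H](Cc2ccccc2)COC1=O | intermediate
5 | syringaldehyde (4-hydroxy-3,5-dimethoxybenzaldehyde) | COc1cc(C=O)cc(OC)c1O | starting material
6 | 3,5-dimethoxy-4-(methoxymethoxy)benzaldehyde | COCOc1c(OC)cc(C=O)cc1OC | intermediate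
7 | Z-dibutylboron enolate of 4 (O–B and aryloxy cis) | CCCCB(CCCC)O/C(=C\Oc1c(I)cc(Br)cc1OC)N1[C@H](Cc2ccccc2)COC1=O | intermediate (not isolated)
8 | dibutylboron aldolate of 9 | COc1cc([C@H](OB(CCCC)CCCC)[C@H](C(=O)N2[C@H](Cc3ccccc3)COC2=O)Oc2c(I)cc(Br)cc2OC)cc(OC)c1OCOC | intermediate (not isolated)
9 | (R)-4-benzyl-3-[(2R,3S)-2-(4-bromo-2-iodo-6-methoxyphenoxy)-3-[3,5-dimethoxy-4-(methoxymethoxy)phenyl]-3-hydroxypropanoyl]oxazolidin-2-one (syn aldol) | COc1cc([C@H](O)[C@H](C(=O)N2[C@H](Cc3ccccc3)COC2=O)Oc2c(I)cc(Br)cc2OC)cc(OC)c1OCOC | intermediate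
10 | (1S,2S)-2-(4-bromo-2-iodo-6-methoxyphenoxy)-1-[3,5-dimethoxy-4-(methoxymethoxy)phenyl]propane-1,3-diol (threo) | COc1cc([C@H](O)[C@H](CO)Oc2c(I)cc(Br)cc2OC)cc(OC)c1OCOC | intermediate
11 | (1S,2S)-2-(4-bromo-2-iodo-6-methoxyphenoxy)-1-[3,5-dimethoxy-4-(methoxymethoxy)phenyl]-3-(trityloxy)propan-1-ol | COc1cc([C@H](O)[C@H](COC(c2ccccc2)(c3ccccc3)c4ccccc4)Oc5c(I)cc(Br)cc5OC)cc(OC)c1OCOC | intermediate
12 | (2S,3S)-7-bromo-2-[3,5-dimethoxy-4-(methoxymethoxy)phenyl]-5-methoxy-3-[(trityloxy)methyl]-2,3-dihydro-1,4-benzodioxine (trans) | COc1cc([C@@H]2Oc3cc(Br)cc(OC)c3O[C@H]2COC(c4ccccc4)(c5ccccc5)c6ccccc6)cc(OC)c1OCOC | intermediate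
13 | acrolein diethyl acetal (3,3-diethoxyprop-1-ene) | C=CC(OCC)OCC | starting material
14 | (2S,3S)-7-[(E)-3,3-diethoxyprop-1-enyl]-2-[3,5-dimethoxy-4-(methoxymethoxy)phenyl]-5-methoxy-3-[(trityloxy)methyl]-2,3-dihydro-1,4-benzodioxine | COc1cc([C@@H]2Oc3cc(/C=C/C(OCC)OCC)cc(OC)c3O[C@H]2COC(c4ccccc4)(c5ccccc5)c6ccccc6)cc(OC)c1OCOC | intermediate (not isolated)
15 | (E)-3-[(2S,3S)-2-[3,5-dimethoxy-4-(methoxymethoxy)phenyl]-5-methoxy-3-[(trityloxy)methyl]-2,3-dihydro-1,4-benzodioxin-7-yl]prop-2-enal | COc1cc([C@@H]2Oc3cc(/C=C/C=O)cc(OC)c3O[C@H]2COC(c4ccccc4)(c5ccccc5)c6ccccc6)cc(OC)c1OCOC | intermediate (not isolated)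
16 | Bilagrewin, (E)-3-[(2S,3S)-2-(4-hydroxy-3,5-dimethoxyphenyl)-3-(hydroxymethyl)-5-methoxy-2,3-dihydro-1,4-benzodioxin-7-yl]prop-2-enal | COc1cc([C@@H]2Oc3cc(/C=C/C=O)cc(OC)c3O[C@H]2CO)cc(OC)c1O | target

Total step count: 8. Longest linear sequence: 7 steps (steps 1, 2, 4, 5, 6, 7, 8); step 3 is a one-step side branch.

Steps most likely to fail

Step 7. Carbon–oxygen bond formation from a hindered secondary benzylic alkoxide may be slow at 110 °C. This could let base-induced expulsion of the aryloxide by the neighbouring alkoxide (β-aryl ether cleavage through an epoxide) or activation of the carbon–bromine bond compete. The fallback sets out from 11 and reverses the polarity of the arene. Miyaura borylation at the iodide only (PdCl2(dppf), bis(pinacolato)diboron, KOAc, dioxane, 80 °C) would give (1S,2S)-2-[4-bromo-2-methoxy-6-(4,4,5,5-tetramethyl-1,3,2-dioxaborolan-2-yl)phenoxy]-1-[3,5-dimethoxy-4-(methoxymethoxy)phenyl]-3-(trityloxy)propan-1-ol F1. An intramolecular Chan–Lam etherification (Cu(OAc)2, pyridine, 4 Å molecular sieves, O2, CH2Cl2, rt) would then close the same O1–C8a bond oxidatively at room temperature and come back to the route at 12.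

Step 8. Oxidative addition of zerovalent palladium into the electron-rich aryl bromide may be sluggish, and β-hydride elimination toward the acetal carbon would end in a saturated ester after hydrolysis. Prolonged acid could also ionise the benzylic O1–C2 bond once the ring A phenol is free. The fallback sets out from 12. Bromine–lithium exchange and formylation (nBuLi, THF, −78 °C; then DMF) would give (2S,3S)-2-[3,5-dimethoxy-4-(methoxymethoxy)phenyl]-5-methoxy-3-[(trityloxy)methyl]-2,3-dihydro-1,4-benzodioxine-7-carbaldehyde F2. A Wittig reaction with (formylmethylene)triphenylphosphorane (toluene, 80 °C) would then give the (E)-enal and come back to the route at 15, which is deprotected with aqueous HCl in THF as in the second half of step 8 to reach 16.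

Step 2. The doubly ortho-substituted phenoxide may displace chloride slowly, so that acyl transfer (attack on the exocyclic imide carbonyl with loss of the auxiliary) competes. The fallback sets out from 2 and builds the imide by acylation instead of alkylation. Alkylation with tert-butyl bromoacetate (K2CO3, acetone, reflux) would give tert-butyl (4-bromo-2-iodo-6-methoxyphenoxy)acetate F3. Cleavage with TFA in CH2Cl2 would give (4-bromo-2-iodo-6-methoxyphenoxy)acetic acid F4. Mixed-anhydride coupling (PivCl, Et3N, THF; then (R)-4-benzyloxazolidin-2-one, LiCl) would come back to the route at 4.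

Further compounds
F1 | step 7 | (1S,2S)-2-[4-bromo-2-methoxy-6-(4,4,5,5-tetramethyl-1,3,2-dioxaborolan-2-yl)phenoxy]-1-[3,5-dimethoxy-4-(methoxymethoxy)phenyl]-3-(trityloxy)propan-1-ol | COc1cc([C@H](O)[C@H](COC(c2ccccc2)(c3ccccc3)c4ccccc4)Oc5c(B6OC(C)(C)C(C)(C)O6)cc(Br)cc5OC)cc(OC)c1OCOC
F2 | step 8 | (2S,3S)-2-[3,5-dimethoxy-4-(methoxymethoxy)phenyl]-5-methoxy-3-[(trityloxy)methyl]-2,3-dihydro-1,4-benzodioxine-7-carbaldehyde | COc1cc([C@@H]2Oc3cc(C=O)cc(OC)c3O[C@H]2COC(c4ccccc4)(c5ccccc5)c6ccccc6)cc(OC)c1OCOC
F3 | step 2 | tert-butyl (4-bromo-2-iodo-6-methoxyphenoxy)acetate | COc1cc(Br)cc(I)c1OCC(=O)OC(C)(C)C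
F4 | step 2 | (4-bromo-2-iodo-6-methoxyphenoxy)acetic acid | COc1cc(Br)cc(I)c1OCC(=O)O
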